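You want to know when to read this flask and how much E it will hold then, and your hunch is that the percentages carry over from Saturday's run, since D is charged the same.

| flask | J | D | remark | time |
|---|---|---|---|---|
| Saturday's | 1.1 M | 1.2 M | run made earlier |  |
| Tuesday's | 1.8 M | 1.2 M | run made earlier |  |
| Friday's | 0.80 M | 2.4 M | run made earlier |  |
| flask | 0.80 M | 1.20 M |  | 15 h |

| run | time / h | E / % | J / % |
|---|---|---|---|
| Saturday's | 0.667 | 4.9 | 73.0 |
| Saturday's | 2.00 | 5.8 | 49.6 |
| Saturday's | 6.00 | 5.7 | 28.0 |
| Saturday's | 20.0 | 0.8 | 11.0 |
| Tuesday's | 0.667 | 3.6 | 73.8 |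
| Tuesday's | 2.00 | 3.1 | 55.1 |
| Tuesday's | 6.00 | 1.1 | 44.7 |
| Tuesday's | 20.0 | 0 | 32.7 |
| Friday's | 0.667 | 9.2 | 37.8 |
| Friday's | 2.00 | 14.0 | 12.4 |
| Friday's | 6.00 | 13.7 | 1.4 |
| Friday's | 20.0 | 15.4 | 0 |

(each reading ± 1 percentage point)

* time, not beyond 15 h, at which the flask holds most E
* the amount of E, in percent of the J charged, at that time
* earliest time at which at least nineteen twentieths of that best amount are there
* latest time at which they still are



I would not carry percentages over: at the same charge of D, Saturday's tops at 5.8% and Tuesday's at 3.6%, a clear gap. Follow one molecule of J instead. I take it that J can meet D and make E, or meet E and destroy it, since Friday's keeps 15.4% of E at 20.0 h with J at 0%, while Tuesday's falls to 0% with J at 32.7%. J stands in both rates, so the odds at that fork depend on E against D, and E should stop rising at a concentration set by D.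

Read in M, the two tops are 0.0638 M and 0.0648 M, nearly equal within the scatter. I call their mean the ceiling C, the top concentration of E at this charge of D, 0.0643 M. Dividing by the J charged gives 8.04% for the flask, and I expect that top between about 2.00 h and 6.00 h, where Saturday's is flat.

The forecast, a little below my figure, says 7.6% at 3.5 h, with the window from 1.9 h to 7 h, holding that the flask “should follow Saturday's run but keep slightly more E in percentage terms”. The flask gives 9.86% at 2.62 h, with the window from 1.54 h to 4.72 h.

    J + E → Z (k = 0.0176 /M/min)
    J + 2 D → X (k = 0.00520 /M²/min)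
    J + D → E (k = 0.00262 /M/min)

At 2.62 h in the flask, with D at 44.1% of its charge and E at 9.86%, each J molecule makes E at 0.00139 /min and destroys E at 0.00139 /min, level, and the concentration of E over that of D there is 0.149, the value of the selectivity factor, the rate constant of J + D → E over that of J + E → Z, 0.149. Read in M, the flask's C is 0.0789 M, above my 0.0643 M. Carried to the neighbour charged with 1.4 M of J, that C gives 5.64%, and that neighbour's best is 5.63%.

The runs stem from a simulated flask for an exercise, noise included.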